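**Retrosynthetic overview**
1. Target ⇐ C16 α‑methylenation and desilylation of the ten‑membered‑ring enone acetate (bicyclo[7.2.1] core complete).
2. Key step: four‑carbon ring expansion. A samarium ketyl at C11 adds to the C9 ketone of a spiro 1,3‑diketone, the C8–C9 bond breaks (retro‑aldol) and the sulfinate on C14 leaves. Six‑membered ring B becomes the ten‑membered ring, with the C8=C14 enone and C11–O in place.
3. Spiro diketone ⇐ thiolate‑triggered Michael/aldol closure of ring B (C8–C9) ⇐ iodide‑triggered Michael/aldol union (C7–C8, sets C7) of a ring A dialdehyde with (S)‑4‑allylcyclopentenone (ring D).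
4. Ring A dialdehyde ⇐ 3‑methylcyclohexenone (asymmetric conjugate vinylation/allylation, geminal dimethylation, ozonolysis); ring D piece ⇐ (S)‑4‑silyloxycyclopentenone (conjugate allylation/elimination).
5. Ring order: A and D come from the two starting rings; ring B is built as a temporary six‑membered ring (step 6) and expanded to the ten‑membered ring (step 10).

Assumption and labels: (S)‑4‑hydroxycyclopent‑2‑enone (7 non‑hydrogen atoms) is bought as its tert‑butyldimethylsilyl ether; atom labels C1–C20 are the ent‑kaurane labels of the target (ring A = C1–C5, C10; ring D = C8, C14, C13, C16, C15; ten‑membered ring = C5‑C6‑C7‑C8‑C14‑C13‑C12‑C11‑C9‑C10; ring B = C5‑C6‑C7‑C8‑C9‑C10).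

**Step 1**
Reactants: 1 3‑methylcyclohex‑2‑en‑1‑one
Product: 3 (2S,3S)‑3‑ethenyl‑3‑methyl‑2‑(prop‑2‑enyl)cyclohexan‑1‑one, via silylvinyl ketone 2 (not isolated)
Conditions: Me3SiC≡CH, i‑Bu2AlH, hexane, 55 °C; then 1, Cu(OTf)2 (5 mol %), chiral sulfonate‑bearing NHC ligand (as imidazolinium salt, 5 mol %), THF, −78 → 4 °C; allyl acetate, Pd(PPh3)4 (5 mol %), 0 °C → rt; then CF3CO2H, CH2Cl2, 0 °C
Reagents that add atoms: diisobutyl[1‑(trimethylsilyl)ethenyl]aluminium C=C([Si](C)(C)C)[Al](CC(C)C)CC(C)C; allyl acetate C=CCOC(C)=O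
Why: Copper–NHC‑catalysed enantioselective conjugate addition of the silyl‑substituted vinylaluminium creates the C10 quaternary centre, Tsuji–Trost allylation of the aluminium enolate occurs anti to the bulky silylvinyl group (allyl cis to methyl, setting C5), and ipso‑protodesilylation unveils the vinyl group.

**Step 2**
Reactants: 3 (2S,3S)‑3‑ethenyl‑3‑methyl‑2‑(prop‑2‑enyl)cyclohexan‑1‑one
Product: 4 (1S,2R)‑1‑ethenyl‑1,3,3‑trimethyl‑2‑(prop‑2‑enyl)cyclohexane
Conditions: Me2TiCl2 (2 equiv, from Me2Zn + TiCl4), CH2Cl2, −30 → 0 °C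
Reagents that add atoms: dichlorodimethyltitanium C[Ti](C)(Cl)Cl
Why: Reetz geminal dimethylation (methyl addition, ionisation of the titanium alkoxide, second methyl transfer) turns C=O into the C4 CMe2 group without touching C5 or C10.

**Step 3**
Reactants: 4 (1S,2R)‑1‑ethenyl‑1,3,3‑trimethyl‑2‑(prop‑2‑enyl)cyclohexane
Product: 5 (1R,2R)‑1,3,3‑trimethyl‑2‑(2‑oxoethyl)cyclohexane‑1‑carbaldehyde
Conditions: O3, CH2Cl2, −78 °C; PPh3
Reagents that add atoms: ozone [O-][O+]=O
Why: Ozonolysis with reductive work‑up cleaves both terminal alkenes to the C9 (neopentyl) and C7 aldehydes.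

**Step 4**
Reactants: 6 (S)‑4‑(tert‑butyldimethylsilyloxy)cyclopent‑2‑en‑1‑one
Product: 9 (S)‑4‑(prop‑2‑enyl)cyclopent‑2‑en‑1‑one, via silyl enol ether 7 (not isolated), via trans‑silyloxy ketone 8 (not isolated)
Conditions: C3H5MgBr, CuBr·SMe2 (10 mol %), Me3SiCl, THF, −78 °C; 1 M HCl; then DBU, CH2Cl2, 0 °C, 30 min
Reagents that add atoms: allylmagnesium bromide C=CC[Mg]Br
Why: Copper‑catalysed conjugate allylation occurs anti to the silyloxy group and E1cB loss of silanol relays that centre to C13 (chirality transfer), a known route to 4‑substituted cyclopentenones.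

**Step 5**
Reactants: 9 (S)‑4‑(prop‑2‑enyl)cyclopent‑2‑en‑1‑one, 5 (1R,2R)‑1,3,3‑trimethyl‑2‑(2‑oxoethyl)cyclohexane‑1‑carbaldehyde
Product: 11 (7R,13S) Morita–Baylis–Hillman‑type adduct (C7 carbinol linking C6 to C8 of the enone; C9 aldehyde kept; exists largely as the C7–O–C9 lactol), via iodo aldol 10 (not isolated)
Conditions: Et2AlI (1.2 equiv), CH2Cl2, −78 °C, 9 then 5; aq. NaHCO3; then Et3N, CH2Cl2, 0 °C
Reagents that add atoms: none
Why: Nozaki‑type iodide‑triggered Michael–aldol (a Morita–Baylis–Hillman surrogate): iodide adds to C14 anti to the allyl group, the cyclic (E) aluminium enolate adds to the unhindered C7 aldehyde anti to iodine through a closed Zimmerman–Traxler transition state (anti aldol), which sets C7 as R, and Et3N then eliminates HI.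

**Step 6**
Reactants: 11 (7R,13S) Morita–Baylis–Hillman‑type adduct
Product: 12 spiro 7,9‑diol 14‑sulfide (ring B closed by the C8–C9 bond; C9 cis to the C13 allyl group; SPh trans to allyl)
Conditions: Me2AlSPh (3 equiv, from Me3Al + PhSH), CH2Cl2/THF, −78 → −30 °C; aq. Rochelle salt
Reagents that add atoms: dimethylaluminium benzenethiolate C[Al](C)Sc1ccccc1
Why: Tandem thia‑Michael/intramolecular aldol: thiolate adds to C14 anti to the allyl group and the aluminium enolate attacks the C9 aldehyde (released from the lactol) on the face anti to sulfur, which A(1,3) strain at C7 also favours, closing ring B through a chair and creating the C8 quaternary centre with C9 cis to the C13 side chain.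

**Step 7**
Reactants: 12 spiro 7,9‑diol 14‑sulfide
Product: 13 7‑O‑triethylsilyl ether of 12
Conditions: Et3SiCl, imidazole, DMF, 0 °C
Reagents that add atoms: chlorotriethylsilane CC[Si](Cl)(CC)CC
Why: Selective silylation of the less hindered C7 hydroxyl; the C9 carbinol lies between two quaternary carbons.

**Step 8**
Reactants: 13 7‑O‑triethylsilyl ether of 12
Product: 14 spiro 9,15‑diketone 14‑sulfone
Conditions: n‑Pr4N[RuO4] (10 mol %), N‑methylmorpholine N‑oxide (5 equiv), 4 Å MS, CH2Cl2/MeCN, rt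
Reagents that add atoms: N‑methylmorpholine N‑oxide C[N+]1([O-])CCOCC1
Why: Ley–Griffith oxidation converts the C9 carbinol into the ketone and the sulfide into the ozone‑stable sulfone (a better leaving group) in one operation.

**Step 9**
Reactants: 14 spiro 9,15‑diketone 14‑sulfone
Product: 15 C11 aldehyde (13‑(2‑oxoethyl) spiro diketone sulfone)
Conditions: O3, CH2Cl2, −78 °C; Me2S
Reagents that add atoms: ozone [O-][O+]=O
Why: Ozonolysis of the remaining terminal alkene gives the C11 aldehyde; ketones, sulfone and silyl ether are inert.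

**Step 10**
Reactants: 15 C11 aldehyde
Product: 18 ten‑membered‑ring enone 11‑acetate 7‑triethylsilyl ether (16‑demethylene target silyl ether), via tetracyclic cis‑diol 16 (not isolated), via hydroxy enone 17 (not isolated)
Conditions: SmI2 (2.1 equiv, THF), −78 → 0 °C; then Ac2O, DMAP (cat.), 0 °C
Reagents that add atoms: acetic anhydride CC(=O)OC(C)=O
Why: Proposed new method: a samarium‑ketyl four‑carbon ring expansion in which the C11 aldehyde ketyl adds to the C9 ketone through a six‑membered, samarium‑chelated transition state (cis‑diolate, which fixes C11 as S), the trivalent samarium alkoxide at C9 then undergoes retro‑aldol cleavage of C8–C9 and the C15 enolate expels benzenesulfinate (E1cB) to give the C8=C14 enone, so ring B becomes the ten‑membered ring; the closest known reactions are the Dowd–Beckwith ring expansion, the SmI2 pinacol cyclisation of keto aldehydes and retro‑aldol/Grob fragmentations.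

**Step 11**
Reactants: 18 ten‑membered‑ring enone 11‑acetate 7‑triethylsilyl ether
Product: 20 target (5R,7R,10R,11S,13R)‑11‑acetoxy‑7‑hydroxy‑8,9‑seco‑ent‑kaura‑8(14),16‑diene‑9,15‑dione, via target triethylsilyl ether 19 (not isolated)
Conditions: (CH2O)n, PhNHMe·CF3CO2H, THF, 65 °C; then 1 M HCl, THF, 0 °C
Reagents that add atoms: formaldehyde (as paraformaldehyde) C=O
Why: Acid‑mediated Mannich condensation–elimination (Gras α‑methylenation) at C16, the only methylene α to a ketone, followed by acidic cleavage of the silyl ether; no stereocentre is touched.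

**Compound list**
1 | 3‑methylcyclohex‑2‑en‑1‑one | CC1=CC(=O)CCC1 | starting material
2 | (2S,3R)‑3‑methyl‑2‑(prop‑2‑enyl)‑3‑[1‑(trimethylsilyl)ethenyl]cyclohexan‑1‑one | C=C([Si](C)(C)C)[C@]1(C)CCCC(=O)[C@H]1CC=C | intermediate (not isolated)
3 | (2S,3S)‑3‑ethenyl‑3‑methyl‑2‑(prop‑2‑enyl)cyclohexan‑1‑one | C=C[C@]1(C)CCCC(=O)[C@H]1CC=C | intermediate
4 | (1S,2R)‑1‑ethenyl‑1,3,3‑trimethyl‑2‑(prop‑2‑enyl)cyclohexane | C=C[C@]1(C)CCCC(C)(C)[C@H]1CC=C | intermediate
5 | (1R,2R)‑1,3,3‑trimethyl‑2‑(2‑oxoethyl)cyclohexane‑1‑carbaldehyde | O=C[C@]1(C)CCCC(C)(C)[C@H]1CC=O | intermediate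
6 | (S)‑4‑(tert‑butyldimethylsilyloxy)cyclopent‑2‑en‑1‑one | O=C1C[C@H](O[Si](C)(C)C(C)(C)C)C=C1 | starting material
7 | trimethylsilyl enol ether of 8 (C15=C16 enol ether; allyl trans to OSi‑t‑BuMe2) | C1=C(O[Si](C)(C)C)C[C@H](O[Si](C)(C)C(C)(C)C)[C@H]1CC=C | intermediate (not isolated)
8 | (3S,4S)‑4‑(tert‑butyldimethylsilyloxy)‑3‑(prop‑2‑enyl)cyclopentan‑1‑one | C1C(=O)C[C@H](O[Si](C)(C)C(C)(C)C)[C@H]1CC=C | intermediate (not isolated)
9 | (S)‑4‑(prop‑2‑enyl)cyclopent‑2‑en‑1‑one | C=CC[C@@H]1C=CC(=O)C1 | intermediate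
10 | β‑iodo aldol (14‑iodide trans to allyl; C8–C7 bond trans to iodine; 7R; as its aluminium alkoxide) | C1C(=O)[C@H]([C@H](I)[C@H]1CC=C)[C@H](O)C[C@H]1[C@](C)(C=O)CCCC1(C)C | intermediate (not isolated)
11 | (1R,2R)‑2‑{(2R)‑2‑hydroxy‑2‑[(3S)‑5‑oxo‑3‑(prop‑2‑enyl)cyclopent‑1‑en‑1‑yl]ethyl}‑1,3,3‑trimethylcyclohexane‑1‑carbaldehyde (open form of the C7–O–C9 lactol) | C1C(=O)C(=C[C@H]1CC=C)[C@H](O)C[C@H]1[C@](C)(C=O)CCCC1(C)C | intermediate
12 | spiro diol sulfide: trans‑fused rings A/B with 7‑OH (R, equatorial) and 9‑OH (axial); C8 spiro to cyclopentanone ring D (C15=O) carrying 14‑SPh (trans to allyl) and 13‑allyl (cis to C9) | C=CC[C@H]1CC(=O)[C@]2([C@@H]1Sc1ccccc1)[C@H](O)[C@]3(C)CCCC(C)(C)[C@H]3C[C@H]2O | intermediate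
13 | 7‑O‑triethylsilyl ether of 12 | C=CC[C@H]1CC(=O)[C@]2([C@@H]1Sc1ccccc1)[C@H](O)[C@]3(C)CCCC(C)(C)[C@H]3C[C@H]2O[Si](CC)(CC)CC | intermediate
14 | spiro 9,15‑diketone with 14‑phenylsulfonyl, 13‑allyl, 7‑OSiEt3 | C=CC[C@H]1CC(=O)[C@]2([C@@H]1S(=O)(=O)c1ccccc1)C(=O)[C@]3(C)CCCC(C)(C)[C@H]3C[C@H]2O[Si](CC)(CC)CC | intermediate
15 | as 14, with the allyl group cut to the 2‑oxoethyl (C12–C11 aldehyde) chain | O=CC[C@H]1CC(=O)[C@]2([C@@H]1S(=O)(=O)c1ccccc1)C(=O)[C@]3(C)CCCC(C)(C)[C@H]3C[C@H]2O[Si](CC)(CC)CC | intermediate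
16 | tetracyclic cis‑9,11‑diol (C9–C11 bond formed; 9‑hydroxy‑ent‑kauran‑15‑one skeleton with 14‑SO2Ph, 7‑OSiEt3; as its samarium diolate) | O[C@H]1C[C@H]2CC(=O)[C@]3([C@@H]2S(=O)(=O)c2ccccc2)[C@]1(O)[C@]4(C)CCCC(C)(C)[C@H]4C[C@H]3O[Si](CC)(CC)CC | intermediate (not isolated)
17 | ring‑expanded 11‑hydroxy enone (C8–C9 cleaved, C8=C14, 9‑ketone, 7‑OSiEt3; as its samarium alkoxide) | C1C(=O)C2=C[C@H]1C[C@H](O)C(=O)[C@]1(C)CCCC(C)(C)[C@H]1C[C@H]2O[Si](CC)(CC)CC | intermediate (not isolated)
18 | 11‑acetate of 17 (16‑demethylene target 7‑triethylsilyl ether) | C1C(=O)C2=C[C@H]1C[C@H](OC(C)=O)C(=O)[C@]1(C)CCCC(C)(C)[C@H]1C[C@H]2O[Si](CC)(CC)CC | intermediate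
19 | 7‑O‑triethylsilyl ether of the target | C=C1C(=O)C2=C[C@H]1C[C@H](OC(C)=O)C(=O)[C@]1(C)CCCC(C)(C)[C@H]1C[C@H]2O[Si](CC)(CC)CC | intermediate (not isolated)
20 | (5R,7R,10R,11S,13R)‑11‑acetoxy‑7‑hydroxy‑8,9‑seco‑ent‑kaura‑8(14),16‑diene‑9,15‑dione (CNP0165527.2) | C=C1C(=O)C2=C[C@H]1C[C@H](OC(C)=O)C(=O)[C@]1(C)CCCC(C)(C)[C@H]1C[C@H]2O | target

**Step count and risks**
Total: 11 steps. Longest linear sequence: 10 steps (steps 1–3 and 5–11); step 4 is the one‑step side branch.

The three steps most likely to fail are steps 10, 6 and 5.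

Step 10 (the proposed new ring expansion). The C9 ketone sits between two quaternary carbons. The ketyl could instead attack the C15 ketone, which would build a more strained bicyclo[2.2.1] diol. The enone product is also sensitive to excess SmI2. The fallback uses only known reactions and gives up the ring expansion; it sets out from 13 and comes back at 18. DBU (CH2Cl2, rt) reverses the aldol of 13 and expels thiophenolate to give the open‑chain enone aldehyde triethylsilyl ether F1. Ozonolysis (O3; Me2S) then gives the C9,C11‑dialdehyde F2. SmI2‑mediated pinacol macrocyclisation at high dilution closes the ten‑membered ring to the 9,11‑diol F3. Ac2O/pyridine acetylates the less hindered C11 hydroxyl to the 11‑monoacetate F4. Dess–Martin oxidation of the C9 carbinol, with separation of the C11 epimer, gives 18.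

Step 6 (congested quaternary centre; the aldehyde must first be released from the lactol). The fallback separates the two events; it sets out from 9 and 5 and comes back at 13. A Me2AlSPh‑mediated thia‑Michael/aldol at C7 is run with in situ Et3SiOTf/2,6‑lutidine trapping of the aldolate, before it can close onto the C9 aldehyde. This gives the β‑phenylsulfanyl ketone triethylsilyl ether F5. Its free C9 aldehyde is then closed onto C8 by a separate, thermodynamically controlled base‑mediated aldol (catalytic PhSLi, THF, 0 °C) to give 13.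

Step 5 (chemoselectivity between the two aldehydes and the anti selectivity that sets C7). The fallback changes the C7–C8 bond construction; it sets out from 9 and comes back at 11. I2/pyridine α‑iodination of 9 gives (S)‑2‑iodo‑4‑(prop‑2‑enyl)cyclopent‑2‑en‑1‑one F6. Nozaki–Hiyama–Kishi coupling (CrCl2, NiCl2 cat., DMSO) with the unhindered aldehyde of 5 gives 11. C7 is steered by a chiral sulfonamide ligand or corrected by separation.

**Further compounds**
F1 | step 10 | open‑chain enone aldehyde: 7‑O‑triethylsilyl ether of 11 (free C9 aldehyde, 13‑allyl) | C1C(=O)C(=C[C@H]1CC=C)[C@H](O[Si](CC)(CC)CC)C[C@H]1[C@](C)(C=O)CCCC1(C)C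
F2 | step 10 | C9,C11‑dialdehyde from F1 (allyl cut to 2‑oxoethyl) | C1C(=O)C(=C[C@H]1CC=O)[C@H](O[Si](CC)(CC)CC)C[C@H]1[C@](C)(C=O)CCCC1(C)C
F3 | step 10 | ten‑membered‑ring 9,11‑diol 7‑triethylsilyl ether (C9 and C11 as formed, mixture) | C1C(=O)C2=C[C@H]1CC(O)C(O)[C@]1(C)CCCC(C)(C)[C@H]1C[C@H]2O[Si](CC)(CC)CC
F4 | step 10 | 11‑monoacetate of F3 | C1C(=O)C2=C[C@H]1CC(OC(C)=O)C(O)[C@]1(C)CCCC(C)(C)[C@H]1C[C@H]2O[Si](CC)(CC)CC
F5 | step 6 | β‑phenylsulfanyl ketone: thia‑Michael/aldol adduct of 9 and 5 at C7, 7‑O‑triethylsilyl, free C9 aldehyde (SPh trans to allyl, C7 chain trans to SPh) | C1C(=O)[C@H]([C@H](Sc2ccccc2)[C@H]1CC=C)[C@H](O[Si](CC)(CC)CC)C[C@H]1[C@](C)(C=O)CCCC1(C)C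
F6 | step 5 | (S)‑2‑iodo‑4‑(prop‑2‑enyl)cyclopent‑2‑en‑1‑one | C=CC[C@@H]1C=C(I)C(=O)C1
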